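**Remarks on the chemistry.** The target has no stereocentre, so no step needs stereocontrol. Rings are lettered A (2,4,6-trihydroxyphenoxy end) to K (3,4,5-trihydroxyphenoxy end). In rings B, D, F, H and J, C1 carries the oxygen toward ring A, C3 and C5 carry OBn, and C4 carries the oxygen toward ring K. In rings C, E, G and I, C1 carries the oxygen toward ring A, C2 is CH, C3–C5 carry OBn, and C6 carries the oxygen toward ring K (or CHO, OCHO or OH at a chain end). All copper couplings and base treatments of the electron-rich phenols are run under argon.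

**Retrosynthetic overview**
1. The strategy rests on ring A, the terminal benzene-1,3,5-triol whose C2 carries the ether oxygen to C1 of ring B. Its six carbons are C1–C6 of a 6-aryloxy-3,5-dioxohexanoate, so ring A is cut at the C1–C6 bond (Claisen cyclisation) and is the only ring built.
2. The dioxo ester 39 goes back to the B–K decamer phenol 33 (25 benzyl ethers) by O-alkylation with a chloroacetamide and acylation of the methyl acetoacetate dianion.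
3. Phenol 33 is grown from ring B toward ring K by copper-catalysed diaryl ether couplings: B–C phenol 18, three copies of bromo aldehyde dimer 10 (each formyl then turned into the next phenol by Dakin oxidation), and J–K bromide 22.
4. The dimers come from 2,6-bis(benzyloxy)phenols (SNAr on 2,6-difluorobenzaldehydes, then Dakin) and from bromo aldehyde 5 or boronic acid 21, both made from bromide 3.
5. Rings B–K are carried as preformed benzene rings; ring A is closed in step 24, and hydrogenolysis of the 25 benzyl ethers ends the route.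

Key step: step 24

**Route**

Step 1
Reactants: 1 5-bromo-1,2,3-trimethoxybenzene
Product: 2 5-bromobenzene-1,2,3-triol
Conditions: BBr3, CH2Cl2, −78 °C → rt; then H2O
Reagents that add atoms: none
Why: Ether cleavage by BBr3 (complexation of each methoxy oxygen, then bromide attack at methyl) should free all three phenols and leave the aryl bromide untouched.

Step 2
Reactants: 2 5-bromobenzene-1,2,3-triol
Product: 3 5-bromo-1,2,3-tris(benzyloxy)benzene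
Conditions: BnBr, K2CO3, DMF, 60 °C, Ar
Reagents that add atoms: benzyl bromide, SMILES BrCc1ccccc1
Why: Williamson ether synthesis on the three phenoxides, with air excluded to avoid oxidation of the pyrogallol anion.

Step 3
Reactants: 3 5-bromo-1,2,3-tris(benzyloxy)benzene
Product: 5 6-bromo-2,3,4-tris(benzyloxy)benzaldehyde, via iminium chloride 4 (not isolated)
Conditions: POCl3, DMF, 80 °C; then H2O
Reagents that add atoms: N,N-dimethylformamide, SMILES CN(C)C=O; water, SMILES O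
Why: Vilsmeier–Haack formylation: C4 and C6 are the only free positions, are equivalent, and are ortho and para to benzyloxy groups, so a single aldehyde with bromine ortho to the formyl group should form.

Step 4
Reactants: 6 4-bromo-2,6-difluorobenzaldehyde
Product: 7 4-bromo-2,6-bis(benzyloxy)benzaldehyde
Conditions: BnOH, NaH, DMF, 0 °C → rt
Reagents that add atoms: benzyl alcohol, SMILES OCc1ccccc1
Why: Twofold nucleophilic aromatic substitution (SNAr): both fluorines are ortho to the formyl group and are displaced by benzyloxide far faster than the para bromine, so the bromide handle survives.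

Step 5
Reactants: 7 4-bromo-2,6-bis(benzyloxy)benzaldehyde
Product: 9 4-bromo-2,6-bis(benzyloxy)phenol, via aryl formate 8 (not isolated)
Conditions: mCPBA, CH2Cl2, 0 °C → rt; then K2CO3, MeOH, rt
Reagents that add atoms: mCPBA, SMILES O=C(OO)c1cccc(Cl)c1
Why: Dakin-type sequence: Baeyer–Villiger oxidation with migration of the electron-rich 2,6-dialkoxyaryl group gives the aryl formate, whose methanolysis frees the phenol flanked by two benzyloxy groups.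

Step 6
Reactants: 9 4-bromo-2,6-bis(benzyloxy)phenol; 5 6-bromo-2,3,4-tris(benzyloxy)benzaldehyde
Product: 10 bromo dimer aldehyde 2,3,4-tris(benzyloxy)-6-[2,6-bis(benzyloxy)-4-bromophenoxy]benzaldehyde
Conditions: CuI (10 mol %), N,N-dimethylglycine hydrochloride (30 mol %), Cs2CO3, dioxane, 70 °C, Ar
Reagents that add atoms: none
Why: Ullmann-type copper-catalysed diaryl ether coupling: the C–Br bond of 5 is ortho to the formyl group and activated toward monovalent copper, whereas the C–Br bond of 9 is para to a phenoxide oxygen and unactivated, so at 70 °C the ether should form without oligomerisation and the formyl group stays as the masked phenol of ring C.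

Step 7
Reactants: 11 2,6-difluoro-4-hydroxybenzaldehyde
Product: 12 2,6-difluoro-4-(methoxymethoxy)benzaldehyde
Conditions: MOMCl, K2CO3, acetone, 0 °C → rt
Reagents that add atoms: chloromethyl methyl ether, SMILES COCCl
Why: O-alkylation of the acidic 4-hydroxyl by the reactive alkoxymethyl chloride gives the MOM acetal that later marks the ring B hydroxyl reserved for ring A.

Step 8
Reactants: 12 2,6-difluoro-4-(methoxymethoxy)benzaldehyde
Product: 13 2,6-bis(benzyloxy)-4-(methoxymethoxy)benzaldehyde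
Conditions: BnOH, NaH, DMF, 0 → 50 °C
Reagents that add atoms: benzyl alcohol, SMILES OCc1ccccc1
Why: Twofold SNAr as in step 4, both fluorines being ortho to the formyl group; the MOM acetal is stable to alkoxide.

Step 9
Reactants: 13 2,6-bis(benzyloxy)-4-(methoxymethoxy)benzaldehyde
Product: 15 2,6-bis(benzyloxy)-4-(methoxymethoxy)phenol, via aryl formate 14 (not isolated)
Conditions: mCPBA, CH2Cl2, 0 °C → rt; then K2CO3, MeOH, rt
Reagents that add atoms: mCPBA, SMILES O=C(OO)c1cccc(Cl)c1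
Why: Dakin-type sequence as in step 5; the MOM acetal tolerates the weakly acidic peracid and the carbonate.

Step 10
Reactants: 15 2,6-bis(benzyloxy)-4-(methoxymethoxy)phenol; 5 6-bromo-2,3,4-tris(benzyloxy)benzaldehyde
Product: 16 MOM-capped dimer aldehyde 2,3,4-tris(benzyloxy)-6-[2,6-bis(benzyloxy)-4-(methoxymethoxy)phenoxy]benzaldehyde
Conditions: CuI (10 mol %), N,N-dimethylglycine hydrochloride (30 mol %), Cs2CO3, dioxane, 80 °C, Ar
Reagents that add atoms: none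
Why: Ullmann-type coupling of the hindered phenoxide with the formyl-activated bromide as in step 6, here with no competing halide.

Step 11
Reactants: 16 MOM-capped dimer aldehyde
Product: 18 MOM-capped dimer phenol (rings B–C; hydroxyl on C6 of ring C), via dimer aryl formate 17 (not isolated)
Conditions: mCPBA, CH2Cl2, 0 °C → rt; then K2CO3, MeOH/THF, rt
Reagents that add atoms: mCPBA, SMILES O=C(OO)c1cccc(Cl)c1
Why: Dakin-type sequence: the formyl group, flanked by an aryloxy and a benzyloxy group, sits on a very electron-rich ring, so aryl migration to the formate and methanolysis should give the ring C phenol.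

Step 12
Reactants: 3 5-bromo-1,2,3-tris(benzyloxy)benzene
Product: 21 [3,4,5-tris(benzyloxy)phenyl]boronic acid, via aryllithium 19 (not isolated), via lithium triisopropoxyborate 20 (not isolated)
Conditions: n-BuLi, THF, −78 °C; B(OiPr)3, −78 °C → rt; then 1 M HCl
Reagents that add atoms: triisopropyl borate, SMILES CC(C)OB(OC(C)C)OC(C)C; water, SMILES O
Why: Bromine–lithium exchange at −78 °C is faster than any benzylic deprotonation, and the aryllithium is trapped by the borate and hydrolysed to the boronic acid.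

Step 13
Reactants: 9 4-bromo-2,6-bis(benzyloxy)phenol; 21 [3,4,5-tris(benzyloxy)phenyl]boronic acid
Product: 22 bromo dimer J–K 1,2,3-tris(benzyloxy)-5-[2,6-bis(benzyloxy)-4-bromophenoxy]benzene
Conditions: Cu(OAc)2 (20 mol %), pyridine, 4 Å molecular sieves, CH2Cl2, O2 (1 atm), rt
Reagents that add atoms: none
Why: Chan–Lam–Evans O-arylation: the copper-mediated oxidative coupling runs at room temperature with phenols that carry two ortho substituents and does not touch the aryl bromide, which is kept for step 20.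

Step 14
Reactants: 18 MOM-capped dimer phenol; 10 bromo dimer aldehyde
Product: 23 MOM-capped tetramer aldehyde (rings B–E; formyl on C6 of ring E)
Conditions: CuI (20 mol %), N,N-dimethylglycine hydrochloride (60 mol %), Cs2CO3, dioxane, 100 °C, Ar
Reagents that add atoms: none
Why: Ullmann-type coupling in its favourable polarity, a hindered electron-rich phenoxide with an unhindered aryl bromide (two ortho hydrogens); the remote, non-enolisable formyl group of 10 survives the carbonate.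

Step 15
Reactants: 23 MOM-capped tetramer aldehyde
Product: 25 MOM-capped tetramer phenol (rings B–E; hydroxyl on C6 of ring E), via tetramer aryl formate 24 (not isolated)
Conditions: mCPBA, CH2Cl2, 0 °C → rt; then K2CO3, MeOH/THF, rt
Reagents that add atoms: mCPBA, SMILES O=C(OO)c1cccc(Cl)c1
Why: Dakin-type sequence as in step 11; ethers, the MOM acetal and the other arenes are inert to the peracid at this temperature.

Step 16
Reactants: 25 MOM-capped tetramer phenol; 10 bromo dimer aldehyde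
Product: 26 MOM-capped hexamer aldehyde (rings B–G; formyl on C6 of ring G)
Conditions: CuI (20 mol %), N,N-dimethylglycine hydrochloride (60 mol %), Cs2CO3, dioxane, 100 °C, Ar
Reagents that add atoms: none
Why: Ullmann-type coupling of the same kind as step 14, with the same hindered-phenoxide and unhindered-bromide pairing.

Step 17
Reactants: 26 MOM-capped hexamer aldehyde
Product: 28 MOM-capped hexamer phenol (rings B–G; hydroxyl on C6 of ring G), via hexamer aryl formate 27 (not isolated)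
Conditions: mCPBA, CH2Cl2, 0 °C → rt; then K2CO3, MeOH/THF, rt
Reagents that add atoms: mCPBA, SMILES O=C(OO)c1cccc(Cl)c1
Why: Dakin-type sequence as in step 11 on the single formyl group of the chain.

Step 18
Reactants: 28 MOM-capped hexamer phenol; 10 bromo dimer aldehyde
Product: 29 MOM-capped octamer aldehyde (rings B–I; formyl on C6 of ring I)
Conditions: CuI (20 mol %), N,N-dimethylglycine hydrochloride (60 mol %), Cs2CO3, dioxane, 100 °C, Ar
Reagents that add atoms: none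
Why: Ullmann-type coupling of the same kind as step 14.

Step 19
Reactants: 29 MOM-capped octamer aldehyde
Product: 31 MOM-capped octamer phenol (rings B–I; hydroxyl on C6 of ring I), via octamer aryl formate 30 (not isolated)
Conditions: mCPBA, CH2Cl2, 0 °C → rt; then K2CO3, MeOH/THF, rt
Reagents that add atoms: mCPBA, SMILES O=C(OO)c1cccc(Cl)c1
Why: Dakin-type sequence as in step 11.

Step 20
Reactants: 31 MOM-capped octamer phenol; 22 bromo dimer J–K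
Product: 32 MOM-capped decamer (rings B–K; 25 benzyl ethers; OCH2OCH3 on C1 of ring B)
Conditions: CuI (20 mol %), N,N-dimethylglycine hydrochloride (60 mol %), Cs2CO3, dioxane, 105 °C, Ar
Reagents that add atoms: none
Why: Ullmann-type coupling as in step 14; bromide 22 brings rings J and K at once and completes the B–K chain.

Step 21
Reactants: 32 MOM-capped decamer
Product: 33 decamer phenol (rings B–K; 25 benzyl ethers; free hydroxyl on C1 of ring B)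
Conditions: 3 M HCl, MeOH/THF, 50 °C
Reagents that add atoms: none
Why: Acid-catalysed acetal methanolysis removes the MOM group, while benzyl ethers and diaryl ethers are stable to dilute HCl.

Step 22
Reactants: 33 decamer phenol; 34 2-chloro-N-methoxy-N-methylacetamide
Product: 35 decamer Weinreb amide N-methoxy-N-methyl-2-(decamer-oxy)acetamide
Conditions: K2CO3, NaI (cat.), DMF, 60 °C
Reagents that add atoms: none
Why: Williamson alkylation of the unhindered ring B phenoxide by the α-chloro amide (iodide catalysis) installs C5 and C6 of the future triketide as a Weinreb amide.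

Step 23
Reactants: 35 decamer Weinreb amide; 36 methyl acetoacetate
Product: 39 methyl 6-(decamer-oxy)-3,5-dioxohexanoate, via acetoacetate dianion 37 (not isolated), via chelated tetrahedral adduct 38 (not isolated)
Conditions: 36, NaH, THF, 0 °C; n-BuLi, 0 °C; 35, −78 → 0 °C; then 1 M HCl, 0 °C
Reagents that add atoms: none
Why: Acylation of the acetoacetate dianion at its terminal carbon by the Weinreb amide (Huckin–Weiler-type dianion chemistry): the chelated tetrahedral adduct prevents a second addition and collapses to the 3,5-dioxo ester on acidic work-up.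

Step 24
Reactants: 39 methyl 6-(decamer-oxy)-3,5-dioxohexanoate
Product: 41 25-O-benzyl undecamer (ring A as free benzene-1,3,5-triol), via 2-aryloxycyclohexane-1,3,5-trione 40 (not isolated)
Conditions: NaOMe (6 equiv), MeOH/THF (1:1), 0.01 M, 65 °C, Ar; then 1 M HCl, 0 °C
Reagents that add atoms: none
Why: Proposed new method: methoxide deprotonates C4 of 39 and, in a small equilibrium share, C6, whose acidity is raised by the aryloxy oxygen; the C6 carbanion adds to the ester carbonyl C1 and methoxide is expelled, which forms the C1–C6 bond. The closest known reaction type is the base-induced Claisen (Dieckmann-type) cyclisation of 3,5-dioxoalkanoates and 3,5-dioxopimelates to phloroglucinols, the laboratory counterpart of the triketide cyclisation, which has not been shown with an aryloxy group on C6. Ring A closes in a 6-(enolexo)-exo-trig mode, and trione 40 tautomerises to the benzene-1,3,5-triol, whose phenoxide leaves the equilibrium. No stereocentre is formed. The step needs C-acylation through C6 in preference to O-acylation through the C5 enol oxygen (2-pyranone) and to retro-Claisen cleavage: the pyranone is reopened by methoxide whereas aromatisation is irreversible, the diketone is shielded from cleavage as its enolate, and high dilution suppresses intermolecular condensation. The 25 benzyl ethers and nine diaryl ethers are inert to methoxide, and the three new hydroxyls need no protection.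

Step 25
Reactants: 41 25-O-benzyl undecamer
Product: 42 CNP0245174.0
Conditions: H2 (1 atm), Pd/C (10 wt %), THF/MeOH, rt; work-up under Ar
Reagents that add atoms: none
Why: Hydrogenolysis cleaves the 25 benzyl–oxygen bonds on palladium while the diaryl ether bonds and the phenols are inert, which should free the 28-fold phenol.

**Compound list**

1 | 5-bromo-1,2,3-trimethoxybenzene | COc1cc(Br)cc(OC)c1OC | starting material
2 | 5-bromobenzene-1,2,3-triol | Oc1cc(Br)cc(O)c1O | intermediate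
3 | 5-bromo-1,2,3-tris(benzyloxy)benzene | Brc1cc(OCc2ccccc2)c(OCc2ccccc2)c(OCc2ccccc2)c1 | intermediate
4 | N-{[6-bromo-2,3,4-tris(benzyloxy)phenyl]methylidene}-N-methylmethanaminium chloride (iminium chloride) | C[N+](C)=Cc1c(Br)cc(OCc2ccccc2)c(OCc2ccccc2)c1OCc1ccccc1.[Cl-] | intermediate
5 | 6-bromo-2,3,4-tris(benzyloxy)benzaldehyde | O=Cc1c(Br)cc(OCc2ccccc2)c(OCc2ccccc2)c1OCc1ccccc1 | intermediate
6 | 4-bromo-2,6-difluorobenzaldehyde | O=Cc1c(F)cc(Br)cc1F | starting material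
7 | 4-bromo-2,6-bis(benzyloxy)benzaldehyde | O=Cc1c(OCc2ccccc2)cc(Br)cc1OCc1ccccc1 | intermediate
8 | 4-bromo-2,6-bis(benzyloxy)phenyl formate | O=COc1c(OCc2ccccc2)cc(Br)cc1OCc1ccccc1 | intermediate
9 | 4-bromo-2,6-bis(benzyloxy)phenol | Oc1c(OCc2ccccc2)cc(Br)cc1OCc1ccccc1 | intermediate
10 | bromo dimer aldehyde, 2,3,4-tris(benzyloxy)-6-[2,6-bis(benzyloxy)-4-bromophenoxy]benzaldehyde | Brc1cc(OCc2ccccc2)c(c(OCc2ccccc2)c1)Oc1cc(OCc2ccccc2)c(OCc2ccccc2)c(OCc2ccccc2)c1C=O | intermediate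
11 | 2,6-difluoro-4-hydroxybenzaldehyde | O=Cc1c(F)cc(O)cc1F | starting material
12 | 2,6-difluoro-4-(methoxymethoxy)benzaldehyde | COCOc1cc(F)c(C=O)c(F)c1 | intermediate
13 | 2,6-bis(benzyloxy)-4-(methoxymethoxy)benzaldehyde | COCOc1cc(OCc2ccccc2)c(C=O)c(OCc2ccccc2)c1 | intermediate
14 | 2,6-bis(benzyloxy)-4-(methoxymethoxy)phenyl formate | COCOc1cc(OCc2ccccc2)c(OC=O)c(OCc2ccccc2)c1 | intermediate
15 | 2,6-bis(benzyloxy)-4-(methoxymethoxy)phenol | COCOc1cc(OCc2ccccc2)c(O)c(OCc2ccccc2)c1 | intermediate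
16 | MOM-capped dimer aldehyde, 2,3,4-tris(benzyloxy)-6-[2,6-bis(benzyloxy)-4-(methoxymethoxy)phenoxy]benzaldehyde | COCOc1cc(OCc2ccccc2)c(c(OCc2ccccc2)c1)Oc1cc(OCc2ccccc2)c(OCc2ccccc2)c(OCc2ccccc2)c1C=O | intermediate
17 | dimer aryl formate, 2,3,4-tris(benzyloxy)-6-[2,6-bis(benzyloxy)-4-(methoxymethoxy)phenoxy]phenyl formate | COCOc1cc(OCc2ccccc2)c(c(OCc2ccccc2)c1)Oc1cc(OCc2ccccc2)c(OCc2ccccc2)c(OCc2ccccc2)c1OC=O | intermediate
18 | MOM-capped dimer phenol, 2,3,4-tris(benzyloxy)-6-[2,6-bis(benzyloxy)-4-(methoxymethoxy)phenoxy]phenol | COCOc1cc(OCc2ccccc2)c(c(OCc2ccccc2)c1)Oc1cc(OCc2ccccc2)c(OCc2ccccc2)c(OCc2ccccc2)c1O | intermediate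
19 | [3,4,5-tris(benzyloxy)phenyl]lithium | [Li]c1cc(OCc2ccccc2)c(OCc2ccccc2)c(OCc2ccccc2)c1 | intermediate
20 | lithium triisopropoxy[3,4,5-tris(benzyloxy)phenyl]borate | [Li+].CC(C)O[B-](OC(C)C)(OC(C)C)c1cc(OCc2ccccc2)c(OCc2ccccc2)c(OCc2ccccc2)c1 | intermediate
21 | [3,4,5-tris(benzyloxy)phenyl]boronic acid | OB(O)c1cc(OCc2ccccc2)c(OCc2ccccc2)c(OCc2ccccc2)c1 | intermediate
22 | bromo dimer J–K, 1,2,3-tris(benzyloxy)-5-[2,6-bis(benzyloxy)-4-bromophenoxy]benzene | Brc1cc(OCc2ccccc2)c(c(OCc2ccccc2)c1)Oc1cc(OCc2ccccc2)c(OCc2ccccc2)c(OCc2ccccc2)c1 | intermediate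
23 | MOM-capped tetramer aldehyde: rings B–E, OCH2OCH3 on C1 of ring B, CHO on C6 of ring E, ten OBn | COCOc1cc(OCc2ccccc2)c(c(OCc2ccccc2)c1)Oc1cc(OCc2ccccc2)c(OCc2ccccc2)c(OCc2ccccc2)c1Oc1cc(OCc2ccccc2)c(c(OCc2ccccc2)c1)Oc1cc(OCc2ccccc2)c(OCc2ccccc2)c(OCc2ccccc2)c1C=O | intermediate
24 | tetramer aryl formate: as 23 with OCHO on C6 of ring E | COCOc1cc(OCc2ccccc2)c(c(OCc2ccccc2)c1)Oc1cc(OCc2ccccc2)c(OCc2ccccc2)c(OCc2ccccc2)c1Oc1cc(OCc2ccccc2)c(c(OCc2ccccc2)c1)Oc1cc(OCc2ccccc2)c(OCc2ccccc2)c(OCc2ccccc2)c1OC=O | intermediate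
25 | MOM-capped tetramer phenol: as 23 with OH on C6 of ring E | COCOc1cc(OCc2ccccc2)c(c(OCc2ccccc2)c1)Oc1cc(OCc2ccccc2)c(OCc2ccccc2)c(OCc2ccccc2)c1Oc1cc(OCc2ccccc2)c(c(OCc2ccccc2)c1)Oc1cc(OCc2ccccc2)c(OCc2ccccc2)c(OCc2ccccc2)c1O | intermediate
26 | MOM-capped hexamer aldehyde: rings B–G, OCH2OCH3 on C1 of ring B, CHO on C6 of ring G, 15 OBn | COCOc1cc(OCc2ccccc2)c(c(OCc2ccccc2)c1)Oc1cc(OCc2ccccc2)c(OCc2ccccc2)c(OCc2ccccc2)c1Oc1cc(OCc2ccccc2)c(c(OCc2ccccc2)c1)Oc1cc(OCc2ccccc2)c(OCc2ccccc2)c(OCc2ccccc2)c1Oc1cc(OCc2ccccc2)c(c(OCc2ccccc2)c1)Oc1cc(OCc2ccccc2)c(OCc2ccccc2)c(OCc2ccccc2)c1C=O | intermediate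
27 | hexamer aryl formate: as 26 with OCHO on C6 of ring G | COCOc1cc(OCc2ccccc2)c(c(OCc2ccccc2)c1)Oc1cc(OCc2ccccc2)c(OCc2ccccc2)c(OCc2ccccc2)c1Oc1cc(OCc2ccccc2)c(c(OCc2ccccc2)c1)Oc1cc(OCc2ccccc2)c(OCc2ccccc2)c(OCc2ccccc2)c1Oc1cc(OCc2ccccc2)c(c(OCc2ccccc2)c1)Oc1cc(OCc2ccccc2)c(OCc2ccccc2)c(OCc2ccccc2)c1OC=O | intermediate
28 | MOM-capped hexamer phenol: as 26 with OH on C6 of ring G | COCOc1cc(OCc2ccccc2)c(c(OCc2ccccc2)c1)Oc1cc(OCc2ccccc2)c(OCc2ccccc2)c(OCc2ccccc2)c1Oc1cc(OCc2ccccc2)c(c(OCc2ccccc2)c1)Oc1cc(OCc2ccccc2)c(OCc2ccccc2)c(OCc2ccccc2)c1Oc1cc(OCc2ccccc2)c(c(OCc2ccccc2)c1)Oc1cc(OCc2ccccc2)c(OCc2ccccc2)c(OCc2ccccc2)c1O | intermediate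
29 | MOM-capped octamer aldehyde: rings B–I, OCH2OCH3 on C1 of ring B, CHO on C6 of ring I, 20 OBn | COCOc1cc(OCc2ccccc2)c(c(OCc2ccccc2)c1)Oc1cc(OCc2ccccc2)c(OCc2ccccc2)c(OCc2ccccc2)c1Oc1cc(OCc2ccccc2)c(c(OCc2ccccc2)c1)Oc1cc(OCc2ccccc2)c(OCc2ccccc2)c(OCc2ccccc2)c1Oc1cc(OCc2ccccc2)c(c(OCc2ccccc2)c1)Oc1cc(OCc2ccccc2)c(OCc2ccccc2)c(OCc2ccccc2)c1Oc1cc(OCc2ccccc2)c(c(OCc2ccccc2)c1)Oc1cc(OCc2ccccc2)c(OCc2ccccc2)c(OCc2ccccc2)c1C=O | intermediate
30 | octamer aryl formate: as 29 with OCHO on C6 of ring I | COCOc1cc(OCc2ccccc2)c(c(OCc2ccccc2)c1)Oc1cc(OCc2ccccc2)c(OCc2ccccc2)c(OCc2ccccc2)c1Oc1cc(OCc2ccccc2)c(c(OCc2ccccc2)c1)Oc1cc(OCc2ccccc2)c(OCc2ccccc2)c(OCc2ccccc2)c1Oc1cc(OCc2ccccc2)c(c(OCc2ccccc2)c1)Oc1cc(OCc2ccccc2)c(OCc2ccccc2)c(OCc2ccccc2)c1Oc1cc(OCc2ccccc2)c(c(OCc2ccccc2)c1)Oc1cc(OCc2ccccc2)c(OCc2ccccc2)c(OCc2ccccc2)c1OC=O | intermediate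
31 | MOM-capped octamer phenol: as 29 with OH on C6 of ring I | COCOc1cc(OCc2ccccc2)c(c(OCc2ccccc2)c1)Oc1cc(OCc2ccccc2)c(OCc2ccccc2)c(OCc2ccccc2)c1Oc1cc(OCc2ccccc2)c(c(OCc2ccccc2)c1)Oc1cc(OCc2ccccc2)c(OCc2ccccc2)c(OCc2ccccc2)c1Oc1cc(OCc2ccccc2)c(c(OCc2ccccc2)c1)Oc1cc(OCc2ccccc2)c(OCc2ccccc2)c(OCc2ccccc2)c1Oc1cc(OCc2ccccc2)c(c(OCc2ccccc2)c1)Oc1cc(OCc2ccccc2)c(OCc2ccccc2)c(OCc2ccccc2)c1O | intermediate
32 | MOM-capped decamer: rings B–K, OCH2OCH3 on C1 of ring B, 25 OBn | COCOc1cc(OCc2ccccc2)c(c(OCc2ccccc2)c1)Oc1cc(OCc2ccccc2)c(OCc2ccccc2)c(OCc2ccccc2)c1Oc1cc(OCc2ccccc2)c(c(OCc2ccccc2)c1)Oc1cc(OCc2ccccc2)c(OCc2ccccc2)c(OCc2ccccc2)c1Oc1cc(OCc2ccccc2)c(c(OCc2ccccc2)c1)Oc1cc(OCc2ccccc2)c(OCc2ccccc2)c(OCc2ccccc2)c1Oc1cc(OCc2ccccc2)c(c(OCc2ccccc2)c1)Oc1cc(OCc2ccccc2)c(OCc2ccccc2)c(OCc2ccccc2)c1Oc1cc(OCc2ccccc2)c(c(OCc2ccccc2)c1)Oc1cc(OCc2ccccc2)c(OCc2ccccc2)c(OCc2ccccc2)c1 | intermediate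
33 | decamer phenol: rings B–K, OH on C1 of ring B, 25 OBn | Oc1cc(OCc2ccccc2)c(c(OCc2ccccc2)c1)Oc1cc(OCc2ccccc2)c(OCc2ccccc2)c(OCc2ccccc2)c1Oc1cc(OCc2ccccc2)c(c(OCc2ccccc2)c1)Oc1cc(OCc2ccccc2)c(OCc2ccccc2)c(OCc2ccccc2)c1Oc1cc(OCc2ccccc2)c(c(OCc2ccccc2)c1)Oc1cc(OCc2ccccc2)c(OCc2ccccc2)c(OCc2ccccc2)c1Oc1cc(OCc2ccccc2)c(c(OCc2ccccc2)c1)Oc1cc(OCc2ccccc2)c(OCc2ccccc2)c(OCc2ccccc2)c1Oc1cc(OCc2ccccc2)c(c(OCc2ccccc2)c1)Oc1cc(OCc2ccccc2)c(OCc2ccccc2)c(OCc2ccccc2)c1 | intermediate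
34 | 2-chloro-N-methoxy-N-methylacetamide | CON(C)C(=O)CCl | starting material
35 | decamer Weinreb amide: N-methoxy-N-methyl-2-aryloxyacetamide, aryl = B–K decamer bonded through C1 of ring B | CON(C)C(=O)COc1cc(OCc2ccccc2)c(c(OCc2ccccc2)c1)Oc1cc(OCc2ccccc2)c(OCc2ccccc2)c(OCc2ccccc2)c1Oc1cc(OCc2ccccc2)c(c(OCc2ccccc2)c1)Oc1cc(OCc2ccccc2)c(OCc2ccccc2)c(OCc2ccccc2)c1Oc1cc(OCc2ccccc2)c(c(OCc2ccccc2)c1)Oc1cc(OCc2ccccc2)c(OCc2ccccc2)c(OCc2ccccc2)c1Oc1cc(OCc2ccccc2)c(c(OCc2ccccc2)c1)Oc1cc(OCc2ccccc2)c(OCc2ccccc2)c(OCc2ccccc2)c1Oc1cc(OCc2ccccc2)c(c(OCc2ccccc2)c1)Oc1cc(OCc2ccccc2)c(OCc2ccccc2)c(OCc2ccccc2)c1 | intermediate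
36 | methyl acetoacetate | COC(=O)CC(C)=O | starting material
37 | sodium lithium dianion of methyl acetoacetate | [Na+].[Li+].[CH2-]C(=O)C=C([O-])OC | intermediate
38 | chelated tetrahedral adduct of dianion 37 with amide 35 | [Na+].[Li+].CON(C)C([O-])(CC(=O)C=C([O-])OC)COc1cc(OCc2ccccc2)c(c(OCc2ccccc2)c1)Oc1cc(OCc2ccccc2)c(OCc2ccccc2)c(OCc2ccccc2)c1Oc1cc(OCc2ccccc2)c(c(OCc2ccccc2)c1)Oc1cc(OCc2ccccc2)c(OCc2ccccc2)c(OCc2ccccc2)c1Oc1cc(OCc2ccccc2)c(c(OCc2ccccc2)c1)Oc1cc(OCc2ccccc2)c(OCc2ccccc2)c(OCc2ccccc2)c1Oc1cc(OCc2ccccc2)c(c(OCc2ccccc2)c1)Oc1cc(OCc2ccccc2)c(OCc2ccccc2)c(OCc2ccccc2)c1Oc1cc(OCc2ccccc2)c(c(OCc2ccccc2)c1)Oc1cc(OCc2ccccc2)c(OCc2ccccc2)c(OCc2ccccc2)c1 | intermediate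
39 | methyl 6-aryloxy-3,5-dioxohexanoate, aryl = B–K decamer (25 OBn) | COC(=O)CC(=O)CC(=O)COc1cc(OCc2ccccc2)c(c(OCc2ccccc2)c1)Oc1cc(OCc2ccccc2)c(OCc2ccccc2)c(OCc2ccccc2)c1Oc1cc(OCc2ccccc2)c(c(OCc2ccccc2)c1)Oc1cc(OCc2ccccc2)c(OCc2ccccc2)c(OCc2ccccc2)c1Oc1cc(OCc2ccccc2)c(c(OCc2ccccc2)c1)Oc1cc(OCc2ccccc2)c(OCc2ccccc2)c(OCc2ccccc2)c1Oc1cc(OCc2ccccc2)c(c(OCc2ccccc2)c1)Oc1cc(OCc2ccccc2)c(OCc2ccccc2)c(OCc2ccccc2)c1Oc1cc(OCc2ccccc2)c(c(OCc2ccccc2)c1)Oc1cc(OCc2ccccc2)c(OCc2ccccc2)c(OCc2ccccc2)c1 | intermediate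
40 | 2-aryloxycyclohexane-1,3,5-trione, aryl = B–K decamer (25 OBn) | O=C1CC(=O)C(C(=O)C1)Oc1cc(OCc2ccccc2)c(c(OCc2ccccc2)c1)Oc1cc(OCc2ccccc2)c(OCc2ccccc2)c(OCc2ccccc2)c1Oc1cc(OCc2ccccc2)c(c(OCc2ccccc2)c1)Oc1cc(OCc2ccccc2)c(OCc2ccccc2)c(OCc2ccccc2)c1Oc1cc(OCc2ccccc2)c(c(OCc2ccccc2)c1)Oc1cc(OCc2ccccc2)c(OCc2ccccc2)c(OCc2ccccc2)c1Oc1cc(OCc2ccccc2)c(c(OCc2ccccc2)c1)Oc1cc(OCc2ccccc2)c(OCc2ccccc2)c(OCc2ccccc2)c1Oc1cc(OCc2ccccc2)c(c(OCc2ccccc2)c1)Oc1cc(OCc2ccccc2)c(OCc2ccccc2)c(OCc2ccccc2)c1 | intermediate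
41 | 25-O-benzyl undecamer: ring A as free 2,4,6-trihydroxyphenoxy, rings B–K benzylated | Oc1cc(O)c(c(O)c1)Oc1cc(OCc2ccccc2)c(c(OCc2ccccc2)c1)Oc1cc(OCc2ccccc2)c(OCc2ccccc2)c(OCc2ccccc2)c1Oc1cc(OCc2ccccc2)c(c(OCc2ccccc2)c1)Oc1cc(OCc2ccccc2)c(OCc2ccccc2)c(OCc2ccccc2)c1Oc1cc(OCc2ccccc2)c(c(OCc2ccccc2)c1)Oc1cc(OCc2ccccc2)c(OCc2ccccc2)c(OCc2ccccc2)c1Oc1cc(OCc2ccccc2)c(c(OCc2ccccc2)c1)Oc1cc(OCc2ccccc2)c(OCc2ccccc2)c(OCc2ccccc2)c1Oc1cc(OCc2ccccc2)c(c(OCc2ccccc2)c1)Oc1cc(OCc2ccccc2)c(OCc2ccccc2)c(OCc2ccccc2)c1 | intermediate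
42 | CNP0245174.0 (undecameric phlorethol with 28 free hydroxyls) | Oc1cc(O)c(Oc2cc(O)c(Oc3cc(O)c(O)c(O)c3Oc3cc(O)c(Oc4cc(O)c(O)c(O)c4Oc4cc(O)c(Oc5cc(O)c(O)c(O)c5Oc5cc(O)c(Oc6cc(O)c(O)c(O)c6Oc6cc(O)c(Oc7cc(O)c(O)c(O)c7)c(O)c6)c(O)c5)c(O)c4)c(O)c3)c(O)c2)c(O)c1 | target

**Step count**

Total: 25 steps. Longest linear sequence: 17 steps (steps 7–11 and 14–25; equally steps 1–3, 10, 11 and 14–25).

**Steps most likely to fail**

1. Step 24 (key step, proposed new method). The dioxo ester may be diverted into O-acylation to a pyranone that is not reopened, or be cut by retro-Claisen attack of methoxide at C5, so that no arene forms. The fallback uses known chemistry and brings ring A in as an intact arene. It sets out from decamer phenol 33, which is coupled under Ullmann conditions (CuI, N,N-dimethylglycine hydrochloride, Cs2CO3, dioxane, 110 °C) with 2-iodo-1,3,5-tris(benzyloxy)benzene F1, itself obtained from commercial 1,3,5-tris(benzyloxy)benzene and N-iodosuccinimide. This should give the fully benzylated undecamer F2, and hydrogenolysis of its 28 benzyl ethers (H2, Pd/C) comes back to the route at target 42.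

2. Step 6. Chemoselectivity may be lost: copper may also insert into the unactivated C–Br bond of 9 or of product 10, which leads to oligomeric ethers. The fallback gives up dimer 10 and extends the chain one ring at a time with formyl-activated bromides only, so that no nucleophile carries a halogen. It sets out from phenol 18, which is coupled (CuI, N,N-dimethylglycine hydrochloride, Cs2CO3, dioxane) with bromo aldehyde 7, whose bromide is para to the formyl group, to give trimer aldehyde F3. Dakin oxidation through trimer aryl formate F4 gives trimer phenol F5, and coupling of F5 with bromo aldehyde 5 comes back to the route at 23. The same three operations from 25 (pentamer aldehyde F6, pentamer aryl formate F7, pentamer phenol F8) come back at 26, and from 28 (heptamer aldehyde F9, heptamer aryl formate F10, heptamer phenol F11) at 29.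

3. Step 20. Oxidative addition of the unactivated bromide 22 may be slow and the octamer phenoxide may aggregate, so that hydrodebromination of 22 and recovery of 31 dominate. The fallback sets out from 31, which is coupled with the formyl-activated bromide 7 to give nonamer aldehyde F12. Dakin oxidation through nonamer aryl formate F13 gives nonamer phenol F14, whose hydroxyl on ring J is flanked by two benzyloxy groups. Chan–Lam arylation of F14 with boronic acid 21 (Cu(OAc)2, pyridine, O2, CH2Cl2, rt) comes back to the route at 32.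

**Further compounds**

F1 | step 24 | 2-iodo-1,3,5-tris(benzyloxy)benzene | Ic1c(OCc2ccccc2)cc(OCc2ccccc2)cc1OCc1ccccc1
F2 | step 24 | 28-O-benzyl undecamer (ring A as 2,4,6-tris(benzyloxy)phenoxy) | c1ccccc1COc1cc(OCc2ccccc2)c(c(OCc2ccccc2)c1)Oc1cc(OCc2ccccc2)c(c(OCc2ccccc2)c1)Oc1cc(OCc2ccccc2)c(OCc2ccccc2)c(OCc2ccccc2)c1Oc1cc(OCc2ccccc2)c(c(OCc2ccccc2)c1)Oc1cc(OCc2ccccc2)c(OCc2ccccc2)c(OCc2ccccc2)c1Oc1cc(OCc2ccccc2)c(c(OCc2ccccc2)c1)Oc1cc(OCc2ccccc2)c(OCc2ccccc2)c(OCc2ccccc2)c1Oc1cc(OCc2ccccc2)c(c(OCc2ccccc2)c1)Oc1cc(OCc2ccccc2)c(OCc2ccccc2)c(OCc2ccccc2)c1Oc1cc(OCc2ccccc2)c(c(OCc2ccccc2)c1)Oc1cc(OCc2ccccc2)c(OCc2ccccc2)c(OCc2ccccc2)c1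
F3 | step 6 | MOM-capped trimer aldehyde (rings B–D, CHO on C4 of ring D) | COCOc1cc(OCc2ccccc2)c(c(OCc2ccccc2)c1)Oc1cc(OCc2ccccc2)c(OCc2ccccc2)c(OCc2ccccc2)c1Oc1cc(OCc2ccccc2)c(c(OCc2ccccc2)c1)C=O
F4 | step 6 | trimer aryl formate (OCHO on C4 of ring D) | COCOc1cc(OCc2ccccc2)c(c(OCc2ccccc2)c1)Oc1cc(OCc2ccccc2)c(OCc2ccccc2)c(OCc2ccccc2)c1Oc1cc(OCc2ccccc2)c(c(OCc2ccccc2)c1)OC=O
F5 | step 6 | MOM-capped trimer phenol (OH on C4 of ring D) | COCOc1cc(OCc2ccccc2)c(c(OCc2ccccc2)c1)Oc1cc(OCc2ccccc2)c(OCc2ccccc2)c(OCc2ccccc2)c1Oc1cc(OCc2ccccc2)c(c(OCc2ccccc2)c1)O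
F6 | step 6 | MOM-capped pentamer aldehyde (rings B–F, CHO on C4 of ring F) | COCOc1cc(OCc2ccccc2)c(c(OCc2ccccc2)c1)Oc1cc(OCc2ccccc2)c(OCc2ccccc2)c(OCc2ccccc2)c1Oc1cc(OCc2ccccc2)c(c(OCc2ccccc2)c1)Oc1cc(OCc2ccccc2)c(OCc2ccccc2)c(OCc2ccccc2)c1Oc1cc(OCc2ccccc2)c(c(OCc2ccccc2)c1)C=O
F7 | step 6 | pentamer aryl formate (OCHO on C4 of ring F) | COCOc1cc(OCc2ccccc2)c(c(OCc2ccccc2)c1)Oc1cc(OCc2ccccc2)c(OCc2ccccc2)c(OCc2ccccc2)c1Oc1cc(OCc2ccccc2)c(c(OCc2ccccc2)c1)Oc1cc(OCc2ccccc2)c(OCc2ccccc2)c(OCc2ccccc2)c1Oc1cc(OCc2ccccc2)c(c(OCc2ccccc2)c1)OC=O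
F8 | step 6 | MOM-capped pentamer phenol (OH on C4 of ring F) | COCOc1cc(OCc2ccccc2)c(c(OCc2ccccc2)c1)Oc1cc(OCc2ccccc2)c(OCc2ccccc2)c(OCc2ccccc2)c1Oc1cc(OCc2ccccc2)c(c(OCc2ccccc2)c1)Oc1cc(OCc2ccccc2)c(OCc2ccccc2)c(OCc2ccccc2)c1Oc1cc(OCc2ccccc2)c(c(OCc2ccccc2)c1)O
F9 | step 6 | MOM-capped heptamer aldehyde (rings B–H, CHO on C4 of ring H) | COCOc1cc(OCc2ccccc2)c(c(OCc2ccccc2)c1)Oc1cc(OCc2ccccc2)c(OCc2ccccc2)c(OCc2ccccc2)c1Oc1cc(OCc2ccccc2)c(c(OCc2ccccc2)c1)Oc1cc(OCc2ccccc2)c(OCc2ccccc2)c(OCc2ccccc2)c1Oc1cc(OCc2ccccc2)c(c(OCc2ccccc2)c1)Oc1cc(OCc2ccccc2)c(OCc2ccccc2)c(OCc2ccccc2)c1Oc1cc(OCc2ccccc2)c(c(OCc2ccccc2)c1)C=O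
F10 | step 6 | heptamer aryl formate (OCHO on C4 of ring H) | COCOc1cc(OCc2ccccc2)c(c(OCc2ccccc2)c1)Oc1cc(OCc2ccccc2)c(OCc2ccccc2)c(OCc2ccccc2)c1Oc1cc(OCc2ccccc2)c(c(OCc2ccccc2)c1)Oc1cc(OCc2ccccc2)c(OCc2ccccc2)c(OCc2ccccc2)c1Oc1cc(OCc2ccccc2)c(c(OCc2ccccc2)c1)Oc1cc(OCc2ccccc2)c(OCc2ccccc2)c(OCc2ccccc2)c1Oc1cc(OCc2ccccc2)c(c(OCc2ccccc2)c1)OC=O
F11 | step 6 | MOM-capped heptamer phenol (OH on C4 of ring H) | COCOc1cc(OCc2ccccc2)c(c(OCc2ccccc2)c1)Oc1cc(OCc2ccccc2)c(OCc2ccccc2)c(OCc2ccccc2)c1Oc1cc(OCc2ccccc2)c(c(OCc2ccccc2)c1)Oc1cc(OCc2ccccc2)c(OCc2ccccc2)c(OCc2ccccc2)c1Oc1cc(OCc2ccccc2)c(c(OCc2ccccc2)c1)Oc1cc(OCc2ccccc2)c(OCc2ccccc2)c(OCc2ccccc2)c1Oc1cc(OCc2ccccc2)c(c(OCc2ccccc2)c1)O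
F12 | step 20 | MOM-capped nonamer aldehyde (rings B–J, CHO on C4 of ring J) | COCOc1cc(OCc2ccccc2)c(c(OCc2ccccc2)c1)Oc1cc(OCc2ccccc2)c(OCc2ccccc2)c(OCc2ccccc2)c1Oc1cc(OCc2ccccc2)c(c(OCc2ccccc2)c1)Oc1cc(OCc2ccccc2)c(OCc2ccccc2)c(OCc2ccccc2)c1Oc1cc(OCc2ccccc2)c(c(OCc2ccccc2)c1)Oc1cc(OCc2ccccc2)c(OCc2ccccc2)c(OCc2ccccc2)c1Oc1cc(OCc2ccccc2)c(c(OCc2ccccc2)c1)Oc1cc(OCc2ccccc2)c(OCc2ccccc2)c(OCc2ccccc2)c1Oc1cc(OCc2ccccc2)c(c(OCc2ccccc2)c1)C=O
F13 | step 20 | nonamer aryl formate (OCHO on C4 of ring J) | COCOc1cc(OCc2ccccc2)c(c(OCc2ccccc2)c1)Oc1cc(OCc2ccccc2)c(OCc2ccccc2)c(OCc2ccccc2)c1Oc1cc(OCc2ccccc2)c(c(OCc2ccccc2)c1)Oc1cc(OCc2ccccc2)c(OCc2ccccc2)c(OCc2ccccc2)c1Oc1cc(OCc2ccccc2)c(c(OCc2ccccc2)c1)Oc1cc(OCc2ccccc2)c(OCc2ccccc2)c(OCc2ccccc2)c1Oc1cc(OCc2ccccc2)c(c(OCc2ccccc2)c1)Oc1cc(OCc2ccccc2)c(OCc2ccccc2)c(OCc2ccccc2)c1Oc1cc(OCc2ccccc2)c(c(OCc2ccccc2)c1)OC=O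
F14 | step 20 | MOM-capped nonamer phenol (OH on C4 of ring J) | COCOc1cc(OCc2ccccc2)c(c(OCc2ccccc2)c1)Oc1cc(OCc2ccccc2)c(OCc2ccccc2)c(OCc2ccccc2)c1Oc1cc(OCc2ccccc2)c(c(OCc2ccccc2)c1)Oc1cc(OCc2ccccc2)c(OCc2ccccc2)c(OCc2ccccc2)c1Oc1cc(OCc2ccccc2)c(c(OCc2ccccc2)c1)Oc1cc(OCc2ccccc2)c(OCc2ccccc2)c(OCc2ccccc2)c1Oc1cc(OCc2ccccc2)c(c(OCc2ccccc2)c1)Oc1cc(OCc2ccccc2)c(OCc2ccccc2)c(OCc2ccccc2)c1Oc1cc(OCc2ccccc2)c(c(OCc2ccccc2)c1)O
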